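**Retrosynthetic overview**
1. Feature used, in pyrroloindoline numbering (N1-Me, C3a quaternary, benzene ring C3b–C4–C5–C6–C7–C7a, N8-H, C8a aminal): the benzene ring bears the benzofuran oxygen on C4, next to fusion carbon C3b, and the benzofuran carbon on C5. Oxygen beside a ring fusion with a carbon substituent ortho to it is what a furan-yne cycloisomerisation gives. The benzene ring is therefore built from a furan (C7a, C7, C6, C5 and the oxygen) and a terminal alkyne (C3b, C4).
2. Ring C comes last. The C8a–N1 aminal is closed reductively from a 7-bromo-3a-prenyl oxindole. The prenyl group comes from a silyloxyethyl arm (oxidation, Wittig), and bromine enters at C7 before any alkene exists.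
3. Key disconnection: ring B, the benzene ring and the benzofuran ring form in one operation from an acyclic N-acyl-N-(5-alkynylfuran-2-yl)carbamate with an ethynyl group on C3a. The bonds made are C3b–C7a, C4–C5, C4–O and O–C2 of the benzofuran.
4. The imide comes from a quaternary α-ethynyl acid and a furyl carbamate (Sonogashira, Curtius). The acid comes from an α-quaternary pyrrolidinone, a temporary ring that is opened again. Its C3a is set by palladium-catalysed decarboxylative asymmetric allylic alkylation, and the allyl group is cut down to ethynyl.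
5. Ring order: ring B, benzene and furan (step 15), then ring C (step 22).

Key step: step 15

Assumption: the (S)-configured PHOX ligand is taken to deliver allyl to the same enolate face as in the established N-aroyl lactam and 2-alkylcyclohexanone cases. This gives the (R)-lactam drawn in step 3; if the sense were opposite, the (R)-ligand would be used.
Locants C3a, C3b, C4–C7a, N8, C8a and N1 refer to the pyrroloindoline numbering of the target throughout. TBS = tert-butyldimethylsilyl.

**Step 1**
Reactants: 1 aniracetam [1-(4-methoxybenzoyl)pyrrolidin-2-one]; 2 allyl chloroformate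
Product: 3 allyl 1-(4-methoxybenzoyl)-2-oxopyrrolidine-3-carboxylate (racemic)
Conditions: LiN(SiMe3)2 (2.1 equiv), THF, −78 °C; then 2, −78 → −30 °C; aq. NH4Cl
Reagents that add atoms: none
Why: Claisen-type C-acylation of the lithium enolate of an N-aroyl lactam with a chloroformate, in which the second equivalent of base stores the more acidic product as its enolate and so prevents a second acylation.

**Step 2**
Reactants: 3 allyl 1-(4-methoxybenzoyl)-2-oxopyrrolidine-3-carboxylate; 4 tert-butyl(2-iodoethoxy)dimethylsilane
Product: 5 allyl 3-[2-(TBS-oxy)ethyl]-1-(4-methoxybenzoyl)-2-oxopyrrolidine-3-carboxylate (racemic)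
Conditions: Cs2CO3, DMF, 45 °C
Reagents that add atoms: none
Why: SN2 C-alkylation of the soft, doubly stabilised amido ester enolate with a primary iodide, giving a racemic quaternary carbon whose configuration is erased again in step 3.

**Step 3**
Reactants: 5 racemic quaternary allyl ester
Product: 6 (R)-3-allyl-3-[2-(TBS-oxy)ethyl]-1-(4-methoxybenzoyl)pyrrolidin-2-one
Conditions: Pd2(dba)3 (5 mol %), (S)-(CF3)3-t-BuPHOX (12.5 mol %), toluene, 40 °C
Reagents that add atoms: none
Why: Palladium-catalysed decarboxylative asymmetric allylic alkylation (Tsuji–Trost type): zerovalent palladium ionises the allyl ester, CO2 is lost, and the prochiral N-aroyl lactam enolate is allylated inside the pocket of the electron-poor (S)-PHOX ligand, so both enantiomers of 5 should converge on (R)-6 and C3a is set here.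

**Step 4**
Reactants: 6 N-anisoyl allyl lactam
Product: 7 (R)-3-allyl-3-[2-(TBS-oxy)ethyl]pyrrolidin-2-one
Conditions: NaOMe (0.2 equiv), MeOH, 0 °C → rt
Reagents that add atoms: none
Why: Base-catalysed methanolysis (transacylation) of the imide takes place at the exocyclic aroyl carbonyl because the ring carbonyl is shielded by the adjacent quaternary carbon, and the silyl ether is inert to methoxide.

**Step 5**
Reactants: 7 NH allyl lactam
Product: 8 (R)-3-[2-(TBS-oxy)ethyl]-3-[(E)-prop-1-enyl]pyrrolidin-2-one
Conditions: RuHCl(CO)(PPh3)3 (5 mol %), toluene, 110 °C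
Reagents that add atoms: none
Why: Ruthenium hydride alkene isomerisation by hydrometalation and β-hydride elimination moves the terminal double bond to the more stable internal position and must stop there because the next carbon is quaternary, the E/Z composition being irrelevant for step 6.

**Step 6**
Reactants: 8 propenyl lactam
Product: 10 (R)-3-[2-(TBS-oxy)ethyl]-2-oxopyrrolidine-3-carbaldehyde, via ozonide 9 (not isolated)
Conditions: O3, CH2Cl2, −78 °C; then PPh3, −78 °C → rt
Reagents that add atoms: ozone, [O-][O+]=O
Why: Ozonolysis (Criegee mechanism) with reductive work-up cleaves the only C=C bond and leaves a formyl group directly on C3a, which carries no hydrogen and so cannot epimerise.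

**Step 7**
Reactants: 10 formyl lactam
Product: 11 (R)-3-ethynyl-3-[2-(TBS-oxy)ethyl]pyrrolidin-2-one
Conditions: MeC(O)C(N2)P(O)(OMe)2, K2CO3, MeOH, 0 °C → rt
Reagents that add atoms: dimethyl (1-diazo-2-oxopropyl)phosphonate, CC(=O)C(=[N+]=[N-])P(=O)(OC)OC
Why: Seyferth–Gilbert homologation in its Ohira–Bestmann form: the diazophosphonate anion released by methanolysis adds to the non-enolisable aldehyde, and Horner-type elimination, loss of N2 and 1,2-hydride shift give the terminal alkyne, while the unactivated NH lactam is too poor a leaving group for retro-Claisen deformylation.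

**Step 8**
Reactants: 11 ethynyl lactam
Product: 12 tert-butyl (R)-3-ethynyl-3-[2-(TBS-oxy)ethyl]-2-oxopyrrolidine-1-carboxylate
Conditions: Boc2O, DMAP (0.2 equiv), MeCN, rt
Reagents that add atoms: di-tert-butyl dicarbonate, CC(C)(C)OC(=O)OC(=O)OC(C)(C)C
Why: DMAP-catalysed N-acylation of the lactam with Boc2O turns it into an acyl carbamate whose ring carbonyl is activated for step 9 and puts the later N1 protecting group in place.

**Step 9**
Reactants: 12 N-Boc ethynyl lactam
Product: 13 (R)-2-[2-(Boc-amino)ethyl]-2-ethynyl-4-(TBS-oxy)butanoic acid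
Conditions: LiOH, THF/H2O, rt; then 1 M HCl to pH 4, 0 °C
Reagents that add atoms: lithium hydroxide, [Li+].[OH-]
Why: Hydroxide opening of an N-Boc-activated five-membered lactam at the ring carbonyl, which is more electrophilic than the tert-butyl-shielded carbamate carbonyl and is flanked by the slim ethynyl group, frees the C8a carboxyl group and leaves N1 as its Boc carbamate.

**Step 10**
Reactants: 13 Boc-amino acid
Product: 14 (R)-2-{2-[Boc(methyl)amino]ethyl}-2-ethynyl-4-(TBS-oxy)butanoic acid
Conditions: NaH, MeI, THF, 0 °C → rt; then 1 M HCl to pH 4, 0 °C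
Reagents that add atoms: iodomethane, CI
Why: N-alkylation of the sodium carbamate with MeI in THF, the classical N-methylation of Boc-amino acids, in which the poorly soluble sodium carboxylate is not esterified and NaH does not metalate the terminal alkyne; the fully substituted N1 can then no longer close back onto the activated acid in step 14.

**Step 11**
Reactants: 15 2-methylbut-3-yn-2-ol
Product: 16 triethyl[(2-methylbut-3-yn-2-yl)oxy]silane
Conditions: Et3SiCl, imidazole, DMAP (cat.), DMF, rt
Reagents that add atoms: chlorotriethylsilane, CC[Si](Cl)(CC)CC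
Why: Imidazole-promoted silylation gives the tertiary triethylsilyl ether, which removes the acidic OH before steps 13 and 14 and later suppresses ionisation and Meyer–Schuster rearrangement under gold catalysis.

**Step 12**
Reactants: 17 5-bromofuran-2-carboxylic acid; 16 silylated alkynol
Product: 18 5-[3-methyl-3-(triethylsilyloxy)but-1-ynyl]furan-2-carboxylic acid
Conditions: PdCl2(PPh3)2 (3 mol %), CuI (5 mol %), Et3N, DMF, 50 °C; then aq. citric acid
Reagents that add atoms: none
Why: Sonogashira coupling at the acceptor-activated C5–Br bond of the furoate, carried out before nitrogen is introduced so that the sensitive amidofuran is never exposed to palladium and copper.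

**Step 13**
Reactants: 18 alkynylfuroic acid
Product: 21 methyl {5-[3-methyl-3-(triethylsilyloxy)but-1-ynyl]furan-2-yl}carbamate, via acyl azide 19 (not isolated), via isocyanate 20 (not isolated)
Conditions: (PhO)2P(O)N3, Et3N, toluene, rt → 85 °C; then MeOH, 60 °C
Reagents that add atoms: diphenylphosphoryl azide, [N-]=[N+]=NP(=O)(Oc1ccccc1)Oc1ccccc1; methanol, CO
Why: Curtius rearrangement of the furoyl azide places nitrogen on furan C2 (the later C7a), and methanol traps the isocyanate as a methyl carbamate that can be handled.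

**Step 14**
Reactants: 14 quaternary ethynyl acid; 21 furyl carbamate
Product: 23 methyl N-[(R)-2-{2-[Boc(methyl)amino]ethyl}-2-ethynyl-4-(TBS-oxy)butanoyl]-N-{5-[3-methyl-3-(triethylsilyloxy)but-1-ynyl]furan-2-yl}carbamate (cascade precursor), via acid chloride 22 (not isolated)
Conditions: 14, Me2C=C(Cl)NMe2, CH2Cl2, 0 °C; separately 21, n-BuLi, THF, −78 °C; combine, −78 → 0 °C
Reagents that add atoms: none
Why: N-acylation of a lithium N-furylcarbamate with an acid chloride, the standard entry to 2-imidofurans; the α-chloroenamine makes the acid chloride under neutral conditions that spare Boc and silyl groups, and the acid has no α-hydrogen, so neither ketene formation nor epimerisation is possible.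

**Step 15**
Reactants: 23 cascade precursor
Product: 26 methyl (R)-8-{2-[Boc(methyl)amino]ethyl}-8-[2-(TBS-oxy)ethyl]-7-oxo-2-[2-(triethylsilyloxy)propan-2-yl]-7,8-dihydro-6H-furo[2,3-e]indole-6-carboxylate (cascade product), via oxepine 24 (not isolated), via alkynylphenol 25 (not isolated)
Conditions: (Ph3P)AuNTf2 (5 mol %), 4 Å MS, CH2Cl2, 23 °C
Reagents that add atoms: none
Why: Proposed new method: monovalent gold binds the terminal alkyne and the furan C7a=C7 bond attacks its inner carbon 5-exo-dig, which forms C3b–C7a, closes ring B and gives a cyclopropyl gold carbene that fragments (C7–C3b and C7a–O break) to a dienone gold carbene centred on C4. The ynone oxygen adds to the carbene carbon to give oxepine 24 (seven-membered O–C4 closure), its 6π valence isomerisation to the arene oxide forms C4–C5 and thereby closes the six-membered carbocycle, and heterolysis of the C5–O bond with loss of the C4 proton aromatises it to alkynylphenol 25 with the former furan oxygen now on C4. The same catalyst then activates the C5 alkyne and the C4 hydroxyl adds 5-endo-dig, followed by protodeauration, to close the furan ring of 26. The closest known reaction types are the gold-catalysed intramolecular furan-yne phenol synthesis, known for carbon-linked tethers on alkylfurans, and the gold-catalysed cycloisomerisation of 2-alkynylphenols to benzofurans, whereas a nitrogen-linked 2-imidofuran donor, a 5-alkynyl substituent and the merger of both events are untested. No stereocentre is formed and the quaternary C3a is a spectator that cannot epimerise. The step needs chemoselectivity between the two alkynes and regioselective oxygen transfer: only the terminal alkyne lies within five-membered reach of the furan, oxygen stays on C4 because only C4 bears the proton whose loss completes aromatisation and the doubly acylated N8 cannot stabilise the alternative cation, the methyl carbamate on N8 cannot be consumed by dealkylative O-attack on the alkyne as a tert-butyl carbamate could, the silyl ethers shut off hydroalkoxylation, Meyer–Schuster rearrangement and the 1,5-enyne pathway that a prenyl group would open, and room temperature keeps the thermal furan Diels–Alder reaction silent.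

**Step 16**
Reactants: 26 cascade product
Product: 27 (R)-8-{2-[Boc(methyl)amino]ethyl}-8-[2-(TBS-oxy)ethyl]-2-[2-(triethylsilyloxy)propan-2-yl]-6,8-dihydro-7H-furo[2,3-e]indol-7-one (N8-H)
Conditions: K2CO3 (0.5 equiv), MeOH, 0 °C → rt
Reagents that add atoms: none
Why: Methanolysis of the N-acyl carbamate: methoxide attacks the unhindered carbamate carbonyl rather than the C8a carbonyl next to the quaternary C3a, the stabilised oxindole anion leaves, and the ordinary N1 Boc carbamate and both silyl ethers are not touched.

**Step 17**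
Reactants: 27 N8-H furo-oxindole
Product: 28 the 5-bromo derivative of 27 (furoindolone numbering; bromine on C7 in pyrroloindoline numbering)
Conditions: NBS (1.0 equiv), MeCN, −20 → 0 °C, dark
Reagents that add atoms: N-bromosuccinimide, O=C1CCC(=O)N1Br
Why: Electrophilic aromatic bromination: C7 is ortho to the free anilide N8-H and para to the benzofuran oxygen on C4 and is thus the most activated open position, whereas its only rival, the furan β-carbon, is screened by the neighbouring CMe2OSiEt3 group, and no alkene is present yet.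

**Step 18**
Reactants: 28 bromide
Product: 29 (R)-5-bromo-8-{2-[Boc(methyl)amino]ethyl}-8-(2-hydroxyethyl)-2-(2-hydroxypropan-2-yl)-6,8-dihydro-7H-furo[2,3-e]indol-7-one
Conditions: Bu4NF (3 equiv), THF, 0 °C → rt
Reagents that add atoms: none
Why: Fluoride-induced cleavage of both silyl ethers, driven by Si–F bond formation; the oxindole is no longer N-acylated, so the liberated primary alkoxide cannot open ring B by translactonisation.

**Step 19**
Reactants: 29 diol
Product: 30 (R)-2-(5-bromo-8-{2-[Boc(methyl)amino]ethyl}-2-(2-hydroxypropan-2-yl)-7-oxo-7,8-dihydro-6H-furo[2,3-e]indol-8-yl)acetaldehyde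
Conditions: Dess–Martin periodinane, NaHCO3, CH2Cl2, 0 °C → rt
Reagents that add atoms: none
Why: Dess–Martin oxidation converts the only oxidisable (primary) alcohol into the aldehyde under buffered, non-acidic conditions, the tertiary alcohol being inert.

**Step 20**
Reactants: 30 aldehyde
Product: 31 (S)-5-bromo-8-{2-[Boc(methyl)amino]ethyl}-2-(2-hydroxypropan-2-yl)-8-(3-methylbut-2-enyl)-6,8-dihydro-7H-furo[2,3-e]indol-7-one
Conditions: [i-PrPPh3]I (4.5 equiv), KN(SiMe3)2 (4.3 equiv), THF, 0 °C; then 30, −78 °C → rt
Reagents that add atoms: isopropyltriphenylphosphonium iodide, CC(C)[P+](c1ccccc1)(c1ccccc1)c1ccccc1.[I-]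
Why: Wittig olefination with the non-stabilised isopropylidene ylide, used in excess because N8-H and the tertiary OH each tie up one equivalent reversibly, builds the trisubstituted prenyl alkene without any E/Z issue (the descriptor at C3a changes only because the priorities change).

**Step 21**
Reactants: 31 prenyl oxindole
Product: 33 (S)-5-bromo-2-(2-hydroxypropan-2-yl)-8-(3-methylbut-2-enyl)-8-[2-(methylamino)ethyl]-6,8-dihydro-7H-furo[2,3-e]indol-7-one, via silyl carbamate 32 (not isolated)
Conditions: Me3SiOTf (4 equiv), 2,6-lutidine (6 equiv), CH2Cl2, 0 °C; then MeOH, rt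
Reagents that add atoms: none
Why: Silyl triflate-mediated Boc cleavage: the tert-butyl carbamate is converted into a silyl carbamate with loss of isobutene under lutidine buffering, so no strong Brønsted acid meets the prenyl group or the ionisable tertiary benzofuranyl carbinol (masked in situ as its trimethylsilyl ether), and methanol then releases the amine and the alcohol.

**Step 22**
Reactants: 33 amino oxindole
Product: 35 target CNP0306513.1 with (3aS,8aS) configuration, via 3H-indole 34 (not isolated)
Conditions: AlH3·NMe2Et (8 equiv), THF, 0 °C → rt; then aq. potassium sodium tartrate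
Reagents that add atoms: none
Why: Alane reduction of the lactam to the carbinolamine level and loss of the aluminium oxide give 3H-indole 34, to which the tethered N1 amine adds (reductive aminal cyclisation); ring C can only be cis-fused to ring B, so C3a dictates (S) at C8a, and alane spares the aryl bromide, the alkene and the benzofuran.

**Compound list**
1 | aniracetam, 1-(4-methoxybenzoyl)pyrrolidin-2-one | COc1ccc(cc1)C(=O)N1CCCC1=O | starting material
2 | allyl chloroformate | C=CCOC(=O)Cl | starting material
3 | allyl 1-(4-methoxybenzoyl)-2-oxopyrrolidine-3-carboxylate (racemic) | C=CCOC(=O)C1CCN(C(=O)c2ccc(OC)cc2)C1=O | intermediate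
4 | tert-butyl(2-iodoethoxy)dimethylsilane | CC(C)(C)[Si](C)(C)OCCI | starting material
5 | allyl 3-[2-(TBS-oxy)ethyl]-1-(4-methoxybenzoyl)-2-oxopyrrolidine-3-carboxylate (racemic) | C=CCOC(=O)C1(CCO[Si](C)(C)C(C)(C)C)CCN(C(=O)c2ccc(OC)cc2)C1=O | intermediate
6 | (R)-3-allyl-3-[2-(TBS-oxy)ethyl]-1-(4-methoxybenzoyl)pyrrolidin-2-one | C=CC[C@]1(CCO[Si](C)(C)C(C)(C)C)CCN(C(=O)c2ccc(OC)cc2)C1=O | intermediate
7 | (R)-3-allyl-3-[2-(TBS-oxy)ethyl]pyrrolidin-2-one | C=CC[C@]1(CCO[Si](C)(C)C(C)(C)C)CCNC1=O | intermediate
8 | (R)-3-[2-(TBS-oxy)ethyl]-3-[(E)-prop-1-enyl]pyrrolidin-2-one | C/C=C/[C@]1(CCO[Si](C)(C)C(C)(C)C)CCNC1=O | intermediate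
9 | secondary ozonide of 8 (trioxolane carbons unassigned; not isolated) | CC1OOC(O1)[C@]2(CCO[Si](C)(C)C(C)(C)C)CCNC2=O | intermediate
10 | (R)-3-[2-(TBS-oxy)ethyl]-2-oxopyrrolidine-3-carbaldehyde | O=C[C@]1(CCO[Si](C)(C)C(C)(C)C)CCNC1=O | intermediate
11 | (R)-3-ethynyl-3-[2-(TBS-oxy)ethyl]pyrrolidin-2-one | C#C[C@]1(CCO[Si](C)(C)C(C)(C)C)CCNC1=O | intermediate
12 | tert-butyl (R)-3-ethynyl-3-[2-(TBS-oxy)ethyl]-2-oxopyrrolidine-1-carboxylate | C#C[C@]1(CCO[Si](C)(C)C(C)(C)C)CCN(C(=O)OC(C)(C)C)C1=O | intermediate
13 | (R)-2-[2-(Boc-amino)ethyl]-2-ethynyl-4-(TBS-oxy)butanoic acid | C#C[C@](CCO[Si](C)(C)C(C)(C)C)(CCNC(=O)OC(C)(C)C)C(=O)O | intermediate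
14 | (R)-2-{2-[Boc(methyl)amino]ethyl}-2-ethynyl-4-(TBS-oxy)butanoic acid | C#C[C@](CCO[Si](C)(C)C(C)(C)C)(CCN(C)C(=O)OC(C)(C)C)C(=O)O | intermediate
15 | 2-methylbut-3-yn-2-ol | C#CC(C)(C)O | starting material
16 | triethyl[(2-methylbut-3-yn-2-yl)oxy]silane | C#CC(C)(C)O[Si](CC)(CC)CC | intermediate
17 | 5-bromofuran-2-carboxylic acid | O=C(O)c1ccc(Br)o1 | starting material
18 | 5-[3-methyl-3-(triethylsilyloxy)but-1-ynyl]furan-2-carboxylic acid | O=C(O)c1ccc(C#CC(C)(C)O[Si](CC)(CC)CC)o1 | intermediate
19 | acyl azide of 18 (not isolated) | [N-]=[N+]=NC(=O)c1ccc(C#CC(C)(C)O[Si](CC)(CC)CC)o1 | intermediate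
20 | 2-isocyanato-5-[3-methyl-3-(triethylsilyloxy)but-1-ynyl]furan (not isolated) | O=C=Nc1ccc(C#CC(C)(C)O[Si](CC)(CC)CC)o1 | intermediate
21 | methyl {5-[3-methyl-3-(triethylsilyloxy)but-1-ynyl]furan-2-yl}carbamate | COC(=O)Nc1ccc(C#CC(C)(C)O[Si](CC)(CC)CC)o1 | intermediate
22 | acid chloride of 14 (not isolated) | C#C[C@](CCO[Si](C)(C)C(C)(C)C)(CCN(C)C(=O)OC(C)(C)C)C(=O)Cl | intermediate
23 | cascade precursor, (R)-N-acyl-N-(5-alkynylfuran-2-yl) methyl carbamate | C#C[C@](CCO[Si](C)(C)C(C)(C)C)(CCN(C)C(=O)OC(C)(C)C)C(=O)N(C(=O)OC)c1ccc(C#CC(C)(C)O[Si](CC)(CC)CC)o1 | intermediate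
24 | oxepine with ring B closed, oxygen bridging C4 and C5 (not isolated) | CC(C)(C)[Si](C)(C)OCC[C@@]1(CCN(C)C(=O)OC(C)(C)C)C(=O)N(C(=O)OC)C2=CC=C(C#CC(C)(C)O[Si](CC)(CC)CC)OC=C21 | intermediate
25 | methyl (R)-3-{2-[Boc(methyl)amino]ethyl}-3-[2-(TBS-oxy)ethyl]-4-hydroxy-5-[3-methyl-3-(triethylsilyloxy)but-1-ynyl]-2-oxoindoline-1-carboxylate (not isolated) | CC(C)(C)[Si](C)(C)OCC[C@@]1(CCN(C)C(=O)OC(C)(C)C)C(=O)N(C(=O)OC)c2ccc(C#CC(C)(C)O[Si](CC)(CC)CC)c(O)c21 | intermediate
26 | cascade product, N8-CO2Me furo[2,3-e]indol-7-one, (R) | CC(C)(C)[Si](C)(C)OCC[C@@]1(CCN(C)C(=O)OC(C)(C)C)C(=O)N(C(=O)OC)c2ccc3cc(C(C)(C)O[Si](CC)(CC)CC)oc3c21 | intermediate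
27 | N8-H furo[2,3-e]indol-7-one, (R) | CC(C)(C)[Si](C)(C)OCC[C@@]1(CCN(C)C(=O)OC(C)(C)C)C(=O)Nc2ccc3cc(C(C)(C)O[Si](CC)(CC)CC)oc3c21 | intermediate
28 | C7 bromide of 27, (R) | CC(C)(C)[Si](C)(C)OCC[C@@]1(CCN(C)C(=O)OC(C)(C)C)C(=O)Nc2c(Br)cc3cc(C(C)(C)O[Si](CC)(CC)CC)oc3c21 | intermediate
29 | bromo diol, (R) | OCC[C@@]1(CCN(C)C(=O)OC(C)(C)C)C(=O)Nc2c(Br)cc3cc(C(C)(C)O)oc3c21 | intermediate
30 | bromo aldehyde, (R) | O=CC[C@@]1(CCN(C)C(=O)OC(C)(C)C)C(=O)Nc2c(Br)cc3cc(C(C)(C)O)oc3c21 | intermediate
31 | bromo prenyl oxindole with N1(Me)Boc, (S) | CC(C)=CC[C@@]1(CCN(C)C(=O)OC(C)(C)C)C(=O)Nc2c(Br)cc3cc(C(C)(C)O)oc3c21 | intermediate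
32 | trimethylsilyl carbamate and trimethylsilyl ether of 31 after loss of isobutene, (S) (not isolated) | CC(C)=CC[C@@]1(CCN(C)C(=O)O[Si](C)(C)C)C(=O)Nc2c(Br)cc3cc(C(C)(C)O[Si](C)(C)C)oc3c21 | intermediate
33 | bromo prenyl oxindole with free NHMe arm, (S) | CC(C)=CC[C@@]1(CCNC)C(=O)Nc2c(Br)cc3cc(C(C)(C)O)oc3c21 | intermediate
34 | 3H-indole (C8a=N8) with free NHMe arm, (S) (not isolated) | CC(C)=CC[C@@]1(CCNC)C=Nc2c(Br)cc3cc(C(C)(C)O)oc3c21 | intermediate
35 | CNP0306513.1, (3aS,8aS): 7-bromo, 3a-prenyl, N1-methyl, N8-H, 2-(2-hydroxypropan-2-yl)furan fused at C4 (O) and C5 (C) | CC(C)=CC[C@@]12CCN(C)[C@@H]1Nc1c(Br)cc3cc(C(C)(C)O)oc3c12 | target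

**Totals**
Total step count: 22. Longest linear sequence: 19 steps (steps 1–10, then 14–22). Steps 11–13 form the three-step side branch.

**Steps most likely to fail**

1. Step 15 (new method).
What may go wrong:
- The furan carries two acceptor-type substituents and may be too weak a nucleophile. Alkyne hydration or oligomerisation could then outrun cyclopropanation.
- The arene oxide may open in the undesired direction.

Fallback, by known chemistry with the arene bought rather than built: it sets out from 15 and comes back at 31.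
- Commercial 4-hydroxyindolin-2-one (O=C1Cc2c(O)cccc2N1) is condensed with commercial tert-butyl methyl(2-oxoethyl)carbamate (CN(CC=O)C(=O)OC(C)(C)C) under Knoevenagel conditions (piperidine, EtOH). This gives the 3-alkylidene oxindole F1.
- Hydrogenation (H2, Pd/C, EtOAc) gives the 3-alkyl-4-hydroxyoxindole F2.
- NBS (1 equiv, MeCN, −20 °C) brominates para to the phenol, at C7, to give the bromophenol F3.
- NIS fills the remaining activated position ortho to the phenol, C5, to give the bromo-iodophenol F4.
- Sonogashira coupling of the C–I bond with 15, with cyclisation of the 2-alkynylphenol in the same flask (PdCl2(PPh3)2, CuI, Et3N, DMF, 60 °C), gives the C3a-H furo-oxindole F5.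
- Palladium-catalysed asymmetric allylic alkylation of F5 sets C3a and gives 31. It uses tert-butyl (3-methylbut-2-en-1-yl) carbonate (CC(C)=CCOC(=O)OC(C)(C)C), Pd2(dba)3·CHCl3 and the appropriate enantiomer of the DACH-phenyl diphosphine ligand, under the conditions that favour the linear prenyl product.

2. Step 17.
What may go wrong: the electrophile may also attack the furan β-carbon, or a second bromination may occur.
Fallback, replacing electrophilic substitution by C–H borylation and halodeboronation: it sets out from 27 and comes back at 28.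
- Iridium-catalysed borylation ([Ir(OMe)(cod)]2, 4,4'-di-tert-butyl-2,2'-bipyridine, B2pin2, THF, 65 °C) should select the C7–H bond.
- C7 lies next to the small N8-H. The furan β-C–H is blocked by the bulky CMe2OSiEt3 neighbour, and C6–H sits in the peri position of the benzofuran. The product is the C7 pinacol boronate F6.
- CuBr2 in aqueous MeOH at 80 °C converts F6 into 28.

3. Step 14.
What may go wrong: acylation at the neopentyl-type acid chloride may be slowed by steric hindrance, leaving time for the sensitive amidofuran anion to decompose.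
Fallback, forming the C8a–N8 bond from the isocyanate and adding the small acyl group last: it sets out from 14 and from isocyanate 20, and comes back at 23.
- Isocyanate 20 is generated from 18 as in step 13, with the methanol omitted.
- The triethylammonium salt of 14 adds to 20 (DMAP cat., toluene, rt → 60 °C) to give the mixed carbamic carboxylic anhydride F7.
- F7 loses CO2 with intramolecular acyl transfer to give the secondary N-furyl amide F8.
- Deprotonation of the amide N–H (LiN(SiMe3)2, THF, −78 °C) and capture with methyl chloroformate give 23.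

**Further compounds**
F1 | step 15 | tert-butyl [2-(4-hydroxy-2-oxoindolin-3-ylidene)ethyl](methyl)carbamate (E/Z unassigned) | CN(CC=C1C(=O)Nc2cccc(O)c21)C(=O)OC(C)(C)C
F2 | step 15 | tert-butyl [2-(4-hydroxy-2-oxoindolin-3-yl)ethyl](methyl)carbamate (racemic, labile C3) | CN(CCC1C(=O)Nc2cccc(O)c21)C(=O)OC(C)(C)C
F3 | step 15 | tert-butyl [2-(7-bromo-4-hydroxy-2-oxoindolin-3-yl)ethyl](methyl)carbamate (racemic) | CN(CCC1C(=O)Nc2c(Br)ccc(O)c21)C(=O)OC(C)(C)C
F4 | step 15 | tert-butyl [2-(7-bromo-4-hydroxy-5-iodo-2-oxoindolin-3-yl)ethyl](methyl)carbamate (racemic) | CN(CCC1C(=O)Nc2c(Br)cc(I)c(O)c21)C(=O)OC(C)(C)C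
F5 | step 15 | tert-butyl {2-[5-bromo-2-(2-hydroxypropan-2-yl)-7-oxo-7,8-dihydro-6H-furo[2,3-e]indol-8-yl]ethyl}(methyl)carbamate (racemic) | CN(CCC1C(=O)Nc2c(Br)cc3cc(C(C)(C)O)oc3c21)C(=O)OC(C)(C)C
F6 | step 17 | C7 pinacol boronate of 27, (R) | CC(C)(C)[Si](C)(C)OCC[C@@]1(CCN(C)C(=O)OC(C)(C)C)C(=O)Nc2c(B4OC(C)(C)C(C)(C)O4)cc3cc(C(C)(C)O[Si](CC)(CC)CC)oc3c21
F7 | step 14 | mixed carbamic carboxylic anhydride from 14 and 20, (R) | C#C[C@](CCO[Si](C)(C)C(C)(C)C)(CCN(C)C(=O)OC(C)(C)C)C(=O)OC(=O)Nc1ccc(C#CC(C)(C)O[Si](CC)(CC)CC)o1
F8 | step 14 | secondary N-furyl amide of 14, (R) | C#C[C@](CCO[Si](C)(C)C(C)(C)C)(CCN(C)C(=O)OC(C)(C)C)C(=O)Nc1ccc(C#CC(C)(C)O[Si](CC)(CC)CC)o1
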